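**Retrosynthetic overview**
1. C1–C2 is cut last: an intramolecular 2-(methoxycarbonyl)allylboration of a C2 enal, then lactonisation, closes the 14-membered carbocycle and the cis-fused α-methylene-γ-lactone together.
2. The allylboronate arm (C15, C16, C17) is cut at C1=C15: cross-metathesis of a terminal alkene with a boryl acrylate.
3. The 11,12-epoxide comes from matched, hydroxyl-directed epoxidation of a 13R allylic alcohol; the C13 acetate follows.
4. C13, the first stereocentre, is cut at C13–C14: chiral phosphoric acid-catalysed allylboration of an (E)-enal.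
5. That enal is (2E,6E)-farnesyl acetate oxidised at its terminal (E)-methyl group. Ring order: epoxide first, then macrocycle and lactone in one operation.

Assumption: (2E,6E)-farnesyl acetate is bought as the single geometric isomer (otherwise one acetylation of (2E,6E)-farnesol is added); cembrane numbering (C1–C14 ring, C15–C17 lactone carbons) is used for the target.

**Step 1**
Reactants: 1 (2E,6E)-farnesyl acetate
Product: 3 (2E,6E,10E)-3,7,11-trimethyl-12-oxododeca-2,6,10-trien-1-yl acetate, via 12-hydroxyfarnesyl acetate 2 (not isolated)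
Conditions: SeO2 (0.3 equiv), t-BuOOH, salicylic acid (cat.), CH2Cl2, rt; crude, then MnO2, CH2Cl2, rt
Reagents that add atoms: tert-butyl hydroperoxide CC(C)(C)OO
Why: Selenium dioxide allylic oxidation (ene reaction, then [2,3]-sigmatropic shift) goes at the (E)-methyl group of the terminal, most electron-rich trisubstituted alkene of farnesyl esters, and MnO2 converges the allylic alcohol 2 and any aldehyde already formed to the (E)-enal; no stereocentre is made.

**Step 2**
Reactants: 3 (2E,6E,10E)-3,7,11-trimethyl-12-oxododeca-2,6,10-trien-1-yl acetate; 4 allylboronic acid pinacol ester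
Product: 6 (2E,6E,10E,12R)-12-hydroxy-3,7,11-trimethylpentadeca-2,6,10,14-tetraen-1-yl acetate, via O-pinacolboryl ether 5 (not isolated)
Conditions: (R)-TRIP [(R)-3,3′-bis(2,4,6-triisopropylphenyl)-1,1′-binaphthyl-2,2′-diyl hydrogen phosphate] (5 mol %), 4 Å MS, PhMe, −30 °C; aq. NaHCO3
Reagents that add atoms: none
Why: Chiral phosphoric acid-catalysed allylboration through a closed chair transition state (acid OH on a boronate oxygen, P=O on the formyl hydrogen) is expected, by analogy with aryl and conjugated aldehydes, to deliver the allyl group to the Re face of the enal, which sets the first stereocentre as 12R (C13 of the target) by asymmetric organocatalysis; the allylic acetate and the trisubstituted alkenes are inert.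

**Step 3**
Reactants: 6 (2E,6E,10E,12R)-12-hydroxy-3,7,11-trimethylpentadeca-2,6,10,14-tetraen-1-yl acetate
Product: 7 (2E,6E,10R,11R,12R)-10,11-epoxy-12-hydroxy-3,7,11-trimethylpentadeca-2,6,14-trien-1-yl acetate
Conditions: Ti(OiPr)4 (10 mol %), (−)-diisopropyl (2S,3S)-tartrate (12 mol %), t-BuOOH, 4 Å MS, CH2Cl2, −20 °C
Reagents that add atoms: tert-butyl hydroperoxide CC(C)(C)OO
Why: Sharpless asymmetric epoxidation in its matched sense: with the (2S,3S)-tartrate the 12R alcohol is the fast-reacting enantiomer and gives the erythro epoxy alcohol (10R,11R), only the allylic alkene reacts, and the minor 12S alcohol from step 2 is left behind so the ee rises.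

**Step 4**
Reactants: 7 (2E,6E,10R,11R,12R)-10,11-epoxy-12-hydroxy-3,7,11-trimethylpentadeca-2,6,14-trien-1-yl acetate
Product: 8 (2E,6E,10R,11R,12R)-10,11-epoxy-3,7,11-trimethylpentadeca-2,6,14-triene-1,12-diol
Conditions: K2CO3 (0.2 equiv), MeOH, 0 °C
Reagents that add atoms: none
Why: Base-catalysed transesterification removes the primary allylic acetate under conditions too mild for Payne rearrangement at the fully substituted epoxide carbon; no stereocentre is touched.

**Step 5**
Reactants: 8 (2E,6E,10R,11R,12R)-10,11-epoxy-3,7,11-trimethylpentadeca-2,6,14-triene-1,12-diol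
Product: 9 (2E,6E,10R,11R,12R)-10,11-epoxy-12-hydroxy-3,7,11-trimethylpentadeca-2,6,14-trienal
Conditions: MnO2, CH2Cl2, rt
Reagents that add atoms: none
Why: MnO2 oxidises only allylic alcohols, so the primary allylic carbinol becomes the (E)-enal while the C12 hydroxyl, no longer allylic after epoxidation, stays free.

**Step 6**
Reactants: 9 (2E,6E,10R,11R,12R)-10,11-epoxy-12-hydroxy-3,7,11-trimethylpentadeca-2,6,14-trienal
Product: 10 (2E,6E,10R,11S,12R)-12-acetoxy-10,11-epoxy-3,7,11-trimethylpentadeca-2,6,14-trienal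
Conditions: Ac2O, pyridine, DMAP (cat.), CH2Cl2, 0 °C to rt
Reagents that add atoms: acetic anhydride CC(=O)OC(C)=O
Why: DMAP-catalysed acylation installs the acetate of the target with retention and blocks this oxygen from later forming a δ-lactone; the C11 descriptor changes from R to S only because the priorities change.

**Step 7**
Reactants: 11 methyl 2-(bromomethyl)acrylate
Product: 12 methyl 2-[(pinacolboryl)methyl]acrylate
Conditions: B2pin2, CuCl, LiCl, KOAc, DMF, rt
Reagents that add atoms: bis(pinacolato)diboron CC1(C)OB(OC1(C)C)B1OC(C)(C)C(C)(C)O1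
Why: Borylcopper made from B2pin2, CuCl and KOAc substitutes the allylic bromide (direct and allylic-shift attack give the same product here), the standard copper-mediated borylation route to 2-(alkoxycarbonyl)allylboronates.

**Step 8**
Reactants: 10 (2E,6E,10R,11S,12R)-12-acetoxy-10,11-epoxy-3,7,11-trimethylpentadeca-2,6,14-trienal; 12 methyl 2-[(pinacolboryl)methyl]acrylate
Product: 13 methyl (2E,5R,6S,7R,10E,14E)-5-acetoxy-6,7-epoxy-6,10,14-trimethyl-16-oxo-2-[(pinacolboryl)methyl]hexadeca-2,10,14-trienoate
Conditions: 12 (3 equiv), Hoveyda–Grubbs second-generation catalyst RuCl2(H2IMes)(=CH-C6H4-2-OiPr) (7 mol %), 2,6-dichloro-1,4-benzoquinone (cat.), CH2Cl2, 40 °C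
Reagents that add atoms: none
Why: Olefin cross-metathesis between the only monosubstituted alkene of 10 and the gem-disubstituted acrylate 12 gives the trisubstituted enoate with the ester trans to the chain (2E, chain carbon cis to CH2B, the geometry needed in step 9); the conjugated and trisubstituted alkenes do not take part, and uncatalysed addition of this electron-poor allylboronate to the enal is too slow at 40 °C to matter.

**Step 9**
Reactants: 13 methyl (2E,5R,6S,7R,10E,14E)-5-acetoxy-6,7-epoxy-6,10,14-trimethyl-16-oxo-2-[(pinacolboryl)methyl]hexadeca-2,10,14-trienoate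
Product: 15 (1S,2S,3E,7E,11R,12S,13R)-13-acetoxy-11,12-epoxycembra-3,7,15(17)-trien-16,2-olide (the target), via macrocyclic O-boryl hydroxy ester 14 (not isolated)
Conditions: (R)-TRIP (20 mol %), 4 Å MS, PhMe, 50 °C, syringe-pump addition of 13 (final 0.002 M); then PPTS (cat.), rt
Reagents that add atoms: none
Why: Proposed new method: a chiral phosphoric acid-catalysed, macrocyclising intramolecular 2-(alkoxycarbonyl)allylboration with lactonisation; the acid hydrogen-bonds to a pinacol oxygen (raising the Lewis acidity of boron) and its P=O binds the formyl hydrogen, so the otherwise sluggish allylboronate adds through a closed chair transition state inside the chiral pocket, Re-face attack on the enal sets 2S, the chain carbon C14 (cis to CH2B in 13) sits axial and gives the syn adduct 14 (1S), which closes to the cis-fused lactone with loss of MeOBpin, and slow addition keeps 13 dilute but the catalyst concentrated so that ring closure beats oligomerisation; the closest known reactions are the intermolecular chiral phosphoric acid-catalysed allylboration of aldehydes and the strong-acid- or Lewis-acid-catalysed additions of 2-(alkoxycarbonyl)allylboronates to aldehydes that give α-methylene-γ-butyrolactones, neither of which has been run with a chiral acid on this boronate class or as a ring closure.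

**Compound list**
1 | (2E,6E)-farnesyl acetate; (2E,6E)-3,7,11-trimethyldodeca-2,6,10-trien-1-yl acetate | CC(=O)OC/C=C(\C)CC/C=C(\C)CCC=C(C)C | starting material
2 | 12-hydroxyfarnesyl acetate; (2E,6E,10E)-12-hydroxy-3,7,11-trimethyldodeca-2,6,10-trien-1-yl acetate (not isolated) | CC(=O)OC/C=C(\C)CC/C=C(\C)CC/C=C(\C)CO | intermediate
3 | (2E,6E,10E)-3,7,11-trimethyl-12-oxododeca-2,6,10-trien-1-yl acetate | CC(=O)OC/C=C(\C)CC/C=C(\C)CC/C=C(\C)C=O | intermediate
4 | allylboronic acid pinacol ester; 2-allyl-4,4,5,5-tetramethyl-1,3,2-dioxaborolane | C=CCB1OC(C)(C)C(C)(C)O1 | starting material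
5 | O-pinacolboryl ether; (2E,6E,10E,12R)-3,7,11-trimethyl-12-(pinacolboryloxy)pentadeca-2,6,10,14-tetraen-1-yl acetate (not isolated) | CC(=O)OC/C=C(\C)CC/C=C(\C)CC/C=C(\C)[C@H](OB1OC(C)(C)C(C)(C)O1)CC=C | intermediate
6 | (2E,6E,10E,12R)-12-hydroxy-3,7,11-trimethylpentadeca-2,6,10,14-tetraen-1-yl acetate | CC(=O)OC/C=C(\C)CC/C=C(\C)CC/C=C(\C)[C@H](O)CC=C | intermediate
7 | (2E,6E,10R,11R,12R)-10,11-epoxy-12-hydroxy-3,7,11-trimethylpentadeca-2,6,14-trien-1-yl acetate | CC(=O)OC/C=C(\C)CC/C=C(\C)CC[C@H]1O[C@]1(C)[C@H](O)CC=C | intermediate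
8 | (2E,6E,10R,11R,12R)-10,11-epoxy-3,7,11-trimethylpentadeca-2,6,14-triene-1,12-diol | OC/C=C(\C)CC/C=C(\C)CC[C@H]1O[C@]1(C)[C@H](O)CC=C | intermediate
9 | (2E,6E,10R,11R,12R)-10,11-epoxy-12-hydroxy-3,7,11-trimethylpentadeca-2,6,14-trienal | O=C/C=C(\C)CC/C=C(\C)CC[C@H]1O[C@]1(C)[C@H](O)CC=C | intermediate
10 | (2E,6E,10R,11S,12R)-12-acetoxy-10,11-epoxy-3,7,11-trimethylpentadeca-2,6,14-trienal | O=C/C=C(\C)CC/C=C(\C)CC[C@H]1O[C@]1(C)[C@H](OC(C)=O)CC=C | intermediate
11 | methyl 2-(bromomethyl)acrylate | C=C(CBr)C(=O)OC | starting material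
12 | methyl 2-[(pinacolboryl)methyl]acrylate; methyl 2-[(4,4,5,5-tetramethyl-1,3,2-dioxaborolan-2-yl)methyl]prop-2-enoate | C=C(CB1OC(C)(C)C(C)(C)O1)C(=O)OC | intermediate
13 | methyl (2E,5R,6S,7R,10E,14E)-5-acetoxy-6,7-epoxy-6,10,14-trimethyl-16-oxo-2-[(pinacolboryl)methyl]hexadeca-2,10,14-trienoate | O=C/C=C(\C)CC/C=C(\C)CC[C@H]1O[C@]1(C)[C@H](OC(C)=O)C/C=C(\CB2OC(C)(C)C(C)(C)O2)C(=O)OC | intermediate
14 | macrocyclic O-boryl hydroxy ester; methyl 2-[(1S,2S,3E,7E,11R,12S,13R)-13-acetoxy-11,12-epoxy-4,8,12-trimethyl-2-(pinacolboryloxy)cyclotetradeca-3,7-dien-1-yl]acrylate (not isolated) | CC1(C)OB(OC1(C)C)O[C@H]2/C=C(\C)CC/C=C(\C)CC[C@H]3O[C@]3(C)[C@H](OC(C)=O)C[C@H]2C(=C)C(=O)OC | intermediate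
15 | (1S,2S,3E,7E,11R,12S,13R)-13-acetoxy-11,12-epoxycembra-3,7,15(17)-trien-16,2-olide (CNP0146076.4) | C=C1C(=O)O[C@H]2/C=C(\C)CC/C=C(\C)CC[C@H]3O[C@]3(C)[C@H](OC(C)=O)C[C@@H]12 | target

**Step count**
Total steps: 9. Longest linear sequence: 8 (steps 1–6, 8 and 9; step 7 makes reagent 12).

**Steps most likely to fail, most doubtful first**

Step 9, the proposed new ring closure. The doubts are three:
- whether a phosphoric acid turns over the electron-poor allylboronate at high dilution (its N-triflyl phosphoramide analogue would be tried first);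
- whether the catalyst or the C11–C13 stereocentres decide the enal face;
- whether the epoxide tolerates the acid.

The fallback uses known chemistry, sets out from 10 and comes back at 15. Cross-metathesis of 10 with 11 (same ruthenium catalyst, CH2Cl2, 40 °C) gives methyl (2Z,5R,6S,7R,10E,14E)-5-acetoxy-2-(bromomethyl)-6,7-epoxy-6,10,14-trimethyl-16-oxohexadeca-2,10,14-trienoate F1. Intramolecular Nozaki–Hiyama–Kishi-type allylation with CrCl2 (8 equiv, 4 Å MS, THF, rt, syringe pump to 0.002 M) is the established way to close cembranolides from 2-(bromomethyl)enoate aldehydes. It gives methyl 2-[(1S,2S,3E,7E,11R,12S,13R)-13-acetoxy-11,12-epoxy-2-hydroxy-4,8,12-trimethylcyclotetradeca-3,7-dien-1-yl]acrylate F2, which lactonises in the flask or with a trace of PPTS to 15. The cis ring fusion follows from the Z-bromide; the sense relative to C11–C13 is then under substrate control.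

Step 8, cross-metathesis with a gem-disubstituted, boron-bearing acrylate next to a free enal. The fallback moves the metathesis to the alcohol oxidation level and changes the order of the later steps; it sets out from 8 and comes back at 13. Diol 8 and 12 (3 equiv, same ruthenium catalyst, CH2Cl2, 40 °C, no aldehyde in the flask) give methyl (2E,5R,6R,7R,10E,14E)-6,7-epoxy-5,16-dihydroxy-6,10,14-trimethyl-2-[(pinacolboryl)methyl]hexadeca-2,10,14-trienoate F3. MnO2 (CH2Cl2, rt) then gives methyl (2E,5R,6R,7R,10E,14E)-6,7-epoxy-5-hydroxy-6,10,14-trimethyl-16-oxo-2-[(pinacolboryl)methyl]hexadeca-2,10,14-trienoate F4. Ac2O, pyridine and DMAP give 13. This does not help if metathesis with a gem-disubstituted acrylate fails outright; the step 9 fallback has the same dependence.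

Step 1, the allylic oxidation, which is known on this substrate but modest in yield and gives regioisomers and over-oxidation. The fallback sets out from 1 and comes back at 3 in one operation: cross-metathesis of the terminal isopropylidene group of 1 with methacrolein (2-methylprop-2-enal, 5 equiv, same ruthenium catalyst, CH2Cl2, 40 °C) gives the (E)-enal 3 directly. The internal trisubstituted alkenes are far less reactive. New compounds: none F0.

**Further compounds**
F1 | step 9 | methyl (2Z,5R,6S,7R,10E,14E)-5-acetoxy-2-(bromomethyl)-6,7-epoxy-6,10,14-trimethyl-16-oxohexadeca-2,10,14-trienoate | O=C/C=C(\C)CC/C=C(\C)CC[C@H]1O[C@]1(C)[C@H](OC(C)=O)C/C=C(\CBr)C(=O)OC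
F2 | step 9 | methyl 2-[(1S,2S,3E,7E,11R,12S,13R)-13-acetoxy-11,12-epoxy-2-hydroxy-4,8,12-trimethylcyclotetradeca-3,7-dien-1-yl]acrylate | O[C@H]1/C=C(\C)CC/C=C(\C)CC[C@H]2O[C@]2(C)[C@H](OC(C)=O)C[C@H]1C(=C)C(=O)OC
F3 | step 8 | methyl (2E,5R,6R,7R,10E,14E)-6,7-epoxy-5,16-dihydroxy-6,10,14-trimethyl-2-[(pinacolboryl)methyl]hexadeca-2,10,14-trienoate | OC/C=C(\C)CC/C=C(\C)CC[C@H]1O[C@]1(C)[C@H](O)C/C=C(\CB2OC(C)(C)C(C)(C)O2)C(=O)OC
F4 | step 8 | methyl (2E,5R,6R,7R,10E,14E)-6,7-epoxy-5-hydroxy-6,10,14-trimethyl-16-oxo-2-[(pinacolboryl)methyl]hexadeca-2,10,14-trienoate | O=C/C=C(\C)CC/C=C(\C)CC[C@H]1O[C@]1(C)[C@H](O)C/C=C(\CB2OC(C)(C)C(C)(C)O2)C(=O)OC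
F0 | step 1 | none | none
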